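The question was how much of the D had reacted after 8.0 h in Saturday's and Wednesday's flasks, which differ in [L].

| flask | D | L | remark | time |
|---|---|---|---|---|
| summer | 0.30 M | 0.53 M | run made earlier |  |
| midnight | 0.30 M | 0.74 M | run made earlier |  |
| Saturday's | 0.30 M | 0.360 M |  | 8.0 h |
| Wednesday's | 0.30 M | 0.470 M |  | 8.0 h |

| run | time / h | D / % | E / % |
|---|---|---|---|
| summer | 0.417 | 87 | 10 |
| summer | 0.667 | 80 | 20 |
| summer | 1.00 | 76 | 25 |
| summer | 1.50 | 67 | 33 |
| summer | 2.50 | 55 | 44 |
| summer | 4.00 | 46 | 49 |
| summer | 6.00 | 39 | 62 |
| midnight | 0.417 | 81 | 15 |
| midnight | 0.667 | 75 | 25 |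
| midnight | 1.00 | 66 | 33 |
| midnight | 1.50 | 56 | 43 |
| midnight | 2.50 | 42 | 58 |
| midnight | 4.00 | 33 | 67 |
| midnight | 6.00 | 22 | 75 |

(each reading ± 1.5 percentage points)

- part of the D that has reacted at the end, Saturday's
- part of the D that has reacted at the end, Wednesday's
- what raising the concentration of L from its lowest to its highest value here does to the part of the D that has reacted (changes below 5 percentage points count as none) (it rises / it falls / no change)



1. I began with the main step alone, D + L → E, one to one. With [L] charged above [D] charged, its ceiling on conversion was 100% in both new flasks.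

2. I then let each D cost n of L. The specific rate, −d ln[D]/dt, follows free [L], so I divided the midnight value by the summer value at nearly equal [D]. Time and the rate constant dropped out, and the ratio read 2.15. After 0.163 M of D had reacted, one L per D predicted 1.57, which is less than was read. The reading gave n = 2.14, with the scatter of the readings on it, and I took two.

3. That gave the quantity I carried, the L quotient: [L] charged divided by two [D] charged, 60.0% for Saturday's and 78.3% for Wednesday's. At two L per D, it made L the limiting reagent, although [L] charged stood above [D] charged.

4. Finally I added the finite time. The integrated law, fitted to the last summer reading, gave k = 0.551 M⁻¹ h⁻¹. My estimates were 49.5% for Saturday's and 61.2% for Wednesday's, a rise of 12 percentage points.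

The forecast said 51%, 62% and it rises, on other grounds: “a rate constant decaying independently of L”.

The flasks gave 48.7% for Saturday's and 60.5% for Wednesday's: it rises. The gap of 12 points between them was due to the difference in [L].

    D + L ⇌ J + E (K = 3.10, k = 0.710 M⁻¹ h⁻¹)
    L + J ⇌ Q, settled at all times (K = 6100 M⁻¹)
    L ⇌ X (K = 0.350, k = 0.130 h⁻¹)

The second L of step 2 was the parking of L + J as Q. Saturday's stood at 48.7% because of that parking together with the length of the run. Without the parking Saturday's gave 57.8%, and left ten times as long it gave 60.4%, against the L quotient of 60.0%. For a neighbour flask, Wednesday's with 1.2 M of D, the same quotient gave 19.6%, and that flask gave 19.8% after 8.00 h, with 0.63% of its L free.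

The data are calculated for an exercise.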